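**Retrosynthetic overview**
1. The C3=C4 double bond of the pyran is made last, by selenoxide syn-elimination from a 3-phenylselanyl-3,4-dihydro precursor; the C6 isovaleryl group comes from O-to-C acyl transfer onto the acyl-free bicyclic enol.
2. The bicyclic core comes from a monocyclic dihydropyran enol ether and malonyl dichloride in one [3+3] Effenberger cyclization that makes C4a–C5 and C7–C8 and delivers C5–C6–C7.
3. Enabling feature: the pyran oxygen O1 sits on C8a, whose two neighbours in the carbocycle are C4a and C8. Because O1 is already tied into the pyran ring, C8a is a locked enol ether (masked ketone) that can pass nucleophilicity only to these two α-carbons and cannot be O-acylated.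
4. The dihydropyran comes from 1,1,3-triprenylacetone by enantioselective seleno-cycloetherification, which sets C3 as a temporary stereocenter that masks the C3=C4 alkene and steers C4a. The ketone comes from 6-methylhept-5-en-2-one and two prenyl bromides.
5. Ring order: pyran ring first (step 3), carbocycle second (step 4).

Key step: step 4

Remarks on the chemistry:
- Locants of the 2H-chromene skeleton (O1, C2, C3, C4, C4a, C5, C6, C7, C8, C8a) are used for the target and all bicyclic compounds. In the monocyclic pyrans, pyran C5, pyran C6 and the first side-chain carbon on C6 are the future C4a, C8a and C8.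
- β-Dicarbonyl and β-tricarbonyl compounds are written as one enol tautomer.
- The squaramide enantiomer in step 3 is the one that gives the (3S) selenide. If the acylation in step 4 prefers the face syn to selenium, the (3R) selenide is made instead, since C3 is erased in step 6.

Step 1
Reactants: 1 6-methylhept-5-en-2-one; 2 1-bromo-3-methylbut-2-ene (prenyl bromide)
Product: 4 2,10-dimethylundeca-2,9-dien-6-one, via lithium enolate 3 (not isolated)
Conditions: LiN(iPr)2 (1.05 equiv), THF, −78 °C; then 2 (1.1 equiv), −78 °C to 0 °C
Reagents that add atoms: 1-bromo-3-methylbut-2-ene (compound 2), CC(C)=CCBr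
Why: Kinetic deprotonation of the methyl ketone by the hindered amide base at low temperature should give the less substituted enolate, which is C-alkylated by the allylic bromide in an SN2 reaction (ketone enolate alkylation); no stereocenter is formed.

Step 2
Reactants: 4 2,10-dimethylundeca-2,9-dien-6-one; 2 1-bromo-3-methylbut-2-ene
Product: 6 2,10-dimethyl-7-(3-methylbut-2-en-1-yl)undeca-2,9-dien-6-one, via lithium enolate 5 (not isolated)
Conditions: LiN(iPr)2 (1.05 equiv), THF, −78 °C; then 2 (1.1 equiv), −78 °C to 0 °C
Reagents that add atoms: 1-bromo-3-methylbut-2-ene (compound 2), CC(C)=CCBr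
Why: The symmetrical ketone can give only one regioisomeric enolate, and its SN2 C-alkylation (ketone enolate alkylation) installs the second geminal prenyl group; C7 then carries two identical prenyl groups and is not a stereocenter.

Step 3
Reactants: 6 2,10-dimethyl-7-(3-methylbut-2-en-1-yl)undeca-2,9-dien-6-one; 7 N-(phenylselanyl)phthalimide
Product: 8 (3S)-2,2-dimethyl-5-(3-methylbut-2-en-1-yl)-6-(4-methylpent-3-en-1-yl)-3-(phenylselanyl)-3,4-dihydro-2H-pyran
Conditions: 7 (1.1 equiv), 3-{[3,5-bis(trifluoromethyl)phenyl]amino}-4-({3,3-dimethyl-1-oxo-1-[2-(phenanthren-9-yl)pyrrolidin-1-yl]butan-2-yl}amino)cyclobut-3-ene-1,2-dione (10 mol %; the unlike diastereomer, in the enantiomer that leads to the 3S series), HCl (10 mol %), 4 Å molecular sieves, toluene, −40 °C; then Et3N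
Reagents that add atoms: N-(phenylselanyl)phthalimide (compound 7), O=C1c2ccccc2C(=O)N1[Se]c1ccccc1
Why: Proposed new method: the phenylselenenyl chloride formed from 7 and HCl should add reversibly to all three alkenes, but only a seleniranium ion on one of the two geminal prenyl groups can be opened by the ketone oxygen through a six-membered transition state at the tertiary carbon (6-endo, Markovnikov, anti), the chloride-bound chiral squaramide ion pair selecting one of the rapidly equilibrating seleniranium ions so that C3 is set as (S), and loss of the pyran C5 proton then gives the enol ether (both prenyl groups give the same product because C5 becomes sp2); the closest known reaction types are the hydrogen-bond-donor-catalysed enantioselective selenoetherification of alkenyl phenols and the achiral selenium-induced cyclisation of unsaturated ketones and 1,3-dicarbonyl compounds through oxygen to cyclic enol ethers.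

Step 4
Reactants: 8 (3S)-2,2-dimethyl-5-(3-methylbut-2-en-1-yl)-6-(4-methylpent-3-en-1-yl)-3-(phenylselanyl)-3,4-dihydro-2H-pyran; 9 malonyl dichloride
Product: 11 (3S,4aS)-7-hydroxy-2,2-dimethyl-4a,8-bis(3-methylbut-2-en-1-yl)-3-(phenylselanyl)-3,4-dihydro-2H-chromen-5(4aH)-one, via exocyclic enol ether acid chloride 10 (not isolated)
Conditions: 9 (1.3 equiv), 2,6-di-tert-butyl-4-methylpyridine (2.6 equiv), CH2Cl2, −40 °C to 0 °C; aq. NaHCO3, then pH 4 buffer
Reagents that add atoms: malonyl dichloride (compound 9), O=C(Cl)CC(=O)Cl
Why: Effenberger cyclization, a [3+3] α,α'-bis-C-acylation: the enol ether β-carbon of 8 (pyran C5, future C4a) attacks malonyl dichloride (or the chlorocarbonylketene formed from it by the base) to make C4a–C5, loss of HCl through the side-chain CH2 gives exocyclic enol ether 10, and its β-carbon (future C8) attacks the second acid chloride to make C7–C8, after which loss of HCl from C8 and enolisation give the vinylogous ester enol 11. The closest known reaction type is the cyclization of alkyl and silyl enol ethers of ketones with malonyl dichloride to cyclohexane-1,3,5-trione derivatives, which tolerates prenyl side chains and forms α-quaternary carbons. The carbocycle closes by a 6-(enolendo)-exo-trig attack of C8 on the acid chloride carbon C7. The new stereocenter C4a is controlled by the temporary stereocenter C3: next to the gem-dimethyl carbon C2 the phenylselanyl group should sit pseudoaxial on the half-chair and shield one face of the enol ether, so the acylating agent should enter on the opposite face and place C5 trans to selenium, which is (4aS) from (3S); the two C4a epimers are diastereomers, so a minor epimer is removable by chromatography. The step needs C- over O-acylation and reaction at exactly the two α-carbons of C8a, and both follow from the substrate: O1 is already alkylated by C2 inside the pyran ring, so no enolate oxygen exists and the lone pair of O1 can relay nucleophilicity only to pyran C5 and, after proton loss, to the side-chain carbon. The hindered pyridine base takes up HCl so that the tert-alkyl enol ether, the β-alkoxy selenide and the prenyl groups are not exposed to acid.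

Step 5
Reactants: 11 (3S,4aS)-7-hydroxy-2,2-dimethyl-4a,8-bis(3-methylbut-2-en-1-yl)-3-(phenylselanyl)-3,4-dihydro-2H-chromen-5(4aH)-one; 12 3-methylbutanoic acid
Product: 14 (3S,4aS)-7-hydroxy-2,2-dimethyl-6-(3-methylbutanoyl)-4a,8-bis(3-methylbut-2-en-1-yl)-3-(phenylselanyl)-3,4-dihydro-2H-chromen-5(4aH)-one, via enol ester 13 (not isolated)
Conditions: 12 (1.2 equiv), N,N'-dicyclohexylcarbodiimide (1.3 equiv), 4-(dimethylamino)pyridine (0.5 equiv), CH2Cl2, 0 °C to rt
Reagents that add atoms: 3-methylbutanoic acid (compound 12), CC(C)CC(=O)O
Why: Carbodiimide-mediated O-acylation of the enol followed by pyridine-catalysed O-to-C acyl migration (the known C-acylation of cyclic 1,3-diones with carboxylic acids) should place the acyl group on C6, the only free nucleophilic ring carbon, with the chelated 2-acyl-1,3-dione as the thermodynamic sink; no stereocenter is touched.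

Step 6
Reactants: 14 (3S,4aS)-7-hydroxy-2,2-dimethyl-6-(3-methylbutanoyl)-4a,8-bis(3-methylbut-2-en-1-yl)-3-(phenylselanyl)-3,4-dihydro-2H-chromen-5(4aH)-one
Product: 16 (4aS)-7-hydroxy-2,2-dimethyl-6-(3-methylbutanoyl)-4a,8-bis(3-methylbut-2-en-1-yl)-2H-chromen-5(4aH)-one, via selenoxide 15 (not isolated)
Conditions: NaIO4 (1.5 equiv), NaHCO3, THF/MeOH/H2O, 0 °C to rt
Reagents that add atoms: none
Why: Chemoselective oxidation of the selenide to the selenoxide and its spontaneous syn-elimination (selenoxide elimination) should give only the C3=C4 alkene, because C2 carries no hydrogen; this erases the temporary stereocenter C3 and leaves the quaternary C4a untouched.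

**Compound list**
1 | 6-methylhept-5-en-2-one | CC(=O)CCC=C(C)C | starting material
2 | 1-bromo-3-methylbut-2-ene (prenyl bromide) | CC(C)=CCBr | starting material
3 | lithium 6-methylhepta-1,5-dien-2-olate | [Li]OC(=C)CCC=C(C)C | intermediate
4 | 2,10-dimethylundeca-2,9-dien-6-one | CC(C)=CCCC(=O)CCC=C(C)C | intermediate
5 | lithium 2,10-dimethylundeca-2,5,9-trien-6-olate (E/Z mixture at C5=C6, without consequence) | CC(C)=CCC=C(O[Li])CCC=C(C)C | intermediate
6 | 2,10-dimethyl-7-(3-methylbut-2-en-1-yl)undeca-2,9-dien-6-one (achiral) | CC(C)=CCCC(=O)C(CC=C(C)C)CC=C(C)C | intermediate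
7 | N-(phenylselanyl)phthalimide | O=C1c2ccccc2C(=O)N1[Se]c1ccccc1 | starting material
8 | (3S)-2,2-dimethyl-5-(3-methylbut-2-en-1-yl)-6-(4-methylpent-3-en-1-yl)-3-(phenylselanyl)-3,4-dihydro-2H-pyran | CC(C)=CCCC1=C(CC=C(C)C)C[C@H]([Se]c2ccccc2)C(C)(C)O1 | intermediate
9 | malonyl dichloride (propanedioyl dichloride) | O=C(Cl)CC(=O)Cl | starting material
10 | 3-[(3S,5S,6Z)-2,2-dimethyl-5-(3-methylbut-2-en-1-yl)-6-(4-methylpent-3-en-1-ylidene)-3-(phenylselanyl)oxan-5-yl]-3-oxopropanoyl chloride | CC(C)=CC/C=C1\OC(C)(C)[C@@H]([Se]c2ccccc2)C[C@]1(CC=C(C)C)C(=O)CC(=O)Cl | intermediate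
11 | (3S,4aS)-7-hydroxy-2,2-dimethyl-4a,8-bis(3-methylbut-2-en-1-yl)-3-(phenylselanyl)-3,4-dihydro-2H-chromen-5(4aH)-one (selenium trans to C5) | CC(C)=CCC1=C2OC(C)(C)[C@@H]([Se]c3ccccc3)C[C@]2(CC=C(C)C)C(=O)C=C1O | intermediate
12 | 3-methylbutanoic acid | CC(C)CC(=O)O | starting material
13 | (3S,4aS)-2,2-dimethyl-4a,8-bis(3-methylbut-2-en-1-yl)-5-oxo-3-(phenylselanyl)-3,4,4a,5-tetrahydro-2H-chromen-7-yl 3-methylbutanoate | CC(C)=CCC1=C2OC(C)(C)[C@@H]([Se]c3ccccc3)C[C@]2(CC=C(C)C)C(=O)C=C1OC(=O)CC(C)C | intermediate
14 | (3S,4aS)-7-hydroxy-2,2-dimethyl-6-(3-methylbutanoyl)-4a,8-bis(3-methylbut-2-en-1-yl)-3-(phenylselanyl)-3,4-dihydro-2H-chromen-5(4aH)-one | CC(C)=CCC1=C2OC(C)(C)[C@@H]([Se]c3ccccc3)C[C@]2(CC=C(C)C)C(=O)C(C(=O)CC(C)C)=C1O | intermediate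
15 | (3S,4aS)-7-hydroxy-2,2-dimethyl-6-(3-methylbutanoyl)-4a,8-bis(3-methylbut-2-en-1-yl)-3-(phenylseleninyl)-3,4-dihydro-2H-chromen-5(4aH)-one (both configurations at selenium) | CC(C)=CCC1=C2OC(C)(C)[C@@H]([Se](=O)c3ccccc3)C[C@]2(CC=C(C)C)C(=O)C(C(=O)CC(C)C)=C1O | intermediate
16 | (4aS)-7-hydroxy-2,2-dimethyl-6-(3-methylbutanoyl)-4a,8-bis(3-methylbut-2-en-1-yl)-2H-chromen-5(4aH)-one (CNP0111062.2) | CC(C)=CCC1=C2OC(C)(C)C=C[C@]2(CC=C(C)C)C(=O)C(C(=O)CC(C)C)=C1O | target

Total step count: 6. Longest linear sequence: 6 steps (1 to 16).

**Steps most likely to fail**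

Step 3 (proposed new method). The selenium transfer or the ring closure may discriminate poorly between the two alkene faces. A seleniranium ion may instead be captured by the second prenyl group (carbocyclisation), or the ketone may be selenenylated at its α-carbon. Fallback with known chemistry, setting out from 6: benzeneselenenyl chloride in CH2Cl2 at −78 °C, then Et3N, should give the racemic enol ether selenide F1 by the documented selenium-induced cyclofunctionalisation through the carbonyl oxygen. Preparative chromatography of F1 on a polysaccharide-based chiral stationary phase would deliver the (3S) enantiomer, which is 8, and the route continues at 8.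

Step 4 (key step). Acid released during the acylations may open the tert-alkyl enol ether at O1–C2 with selenium participation before the second C–C bond forms, which would lose the regiochemical advantage of the preformed pyran. The ketene derived from malonyl dichloride may oligomerise, and the acylating agent may enter syn to selenium. Fallback, setting out from 8: C-acylation at pyran C5 with tert-butyl 3-chloro-3-oxopropanoate and 2,6-lutidine (CH2Cl2, −40 °C) should give the tert-butyl β-keto ester F2. Heating F2 in toluene at 110 °C should expel tert-butanol to give the acylketene F3, which is trapped under neutral conditions by the exocyclic enol ether carbon to close the carbocycle and return to the route at 11. The two bonds are then made in two operations, with no acid chloride present during ring closure.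

Step 6. The oxidant or the selenium by-products may oxidise the electron-rich acyl-trione enol or the prenyl alkenes, and benzeneselenenic acid may add back to an alkene. Fallback, setting out from 11: the order of the last two steps is reversed. NaIO4 oxidation of 11 at the less electron-rich acyl-free stage should give the selenoxide F4 and, by syn-elimination, the acyl-free chromenone F5. Carbodiimide/4-(dimethylamino)pyridine acylation of F5 with 12 through the enol ester F6 then returns to the route at 16.

**Further compounds**
F1 | step 3 | racemic 2,2-dimethyl-5-(3-methylbut-2-en-1-yl)-6-(4-methylpent-3-en-1-yl)-3-(phenylselanyl)-3,4-dihydro-2H-pyran | CC(C)=CCCC1=C(CC=C(C)C)CC([Se]c2ccccc2)C(C)(C)O1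
F2 | step 4 | tert-butyl 3-[(3S,5S,6Z)-2,2-dimethyl-5-(3-methylbut-2-en-1-yl)-6-(4-methylpent-3-en-1-ylidene)-3-(phenylselanyl)oxan-5-yl]-3-oxopropanoate | CC(C)=CC/C=C1\OC(C)(C)[C@@H]([Se]c2ccccc2)C[C@]1(CC=C(C)C)C(=O)CC(=O)OC(C)(C)C
F3 | step 4 | 3-[(3S,5S,6Z)-2,2-dimethyl-5-(3-methylbut-2-en-1-yl)-6-(4-methylpent-3-en-1-ylidene)-3-(phenylselanyl)oxan-5-yl]-3-oxoprop-1-en-1-one (acylketene) | CC(C)=CC/C=C1\OC(C)(C)[C@@H]([Se]c2ccccc2)C[C@]1(CC=C(C)C)C(=O)C=C=O
F4 | step 6 | (3S,4aS)-7-hydroxy-2,2-dimethyl-4a,8-bis(3-methylbut-2-en-1-yl)-3-(phenylseleninyl)-3,4-dihydro-2H-chromen-5(4aH)-one (both configurations at selenium) | CC(C)=CCC1=C2OC(C)(C)[C@@H]([Se](=O)c3ccccc3)C[C@]2(CC=C(C)C)C(=O)C=C1O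
F5 | step 6 | (4aS)-7-hydroxy-2,2-dimethyl-4a,8-bis(3-methylbut-2-en-1-yl)-2H-chromen-5(4aH)-one | CC(C)=CCC1=C2OC(C)(C)C=C[C@]2(CC=C(C)C)C(=O)C=C1O
F6 | step 6 | (4aS)-2,2-dimethyl-4a,8-bis(3-methylbut-2-en-1-yl)-5-oxo-4a,5-dihydro-2H-chromen-7-yl 3-methylbutanoate | CC(C)=CCC1=C2OC(C)(C)C=C[C@]2(CC=C(C)C)C(=O)C=C1OC(=O)CC(C)C
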